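**Retrosynthetic overview**
1. The target is andrographolide (1) plus one molecule of water added anti across the E-configured C12=C13 alkylidene (OH on C12, H on C13). The decalin, the lactone and the stereocentres C3, C4, C5, C9, C10 and C14 come intact with 1.
2. Key disconnection: the C12–O bond, formed by a boron-tethered oxa-Michael addition in which the C14 hydroxyl carries a B–OH group (from arylboronic acid 2) onto C12. The tether fixes 12R and the cis ring fusion fixes 13R.
3. The 3,19-diol is masked beforehand with the same boronic acid, and both boronates are removed together at the end.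
4. Ring order: no permanent ring is formed. A temporary 1,3,2-dioxaborinane on O3/O19 is made first, then a temporary O12/O14 dioxaborinane fused to the lactone, then both are opened.

Assumption: andrographolide (bulk isolate of Andrographis paniculata, sold in kilogram lots) counts as a cheap commercial starting material. Labdane numbering is used: C3–OH, C19–OH, C8=C17, C12=C13, C14–OH, C15 lactone CH2, C16 lactone C=O. Ar = 3,4,5-trimethoxyphenyl.

**Route**

Step 1
Reactants: 1 andrographolide; 2 3,4,5-trimethoxyphenylboronic acid
Product: 3 andrographolide 3,19-O-(3,4,5-trimethoxyphenyl)boronate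
Conditions: 2 (1.05 equiv), THF, rt, 2 h; then evaporation from PhMe (3×) to remove water
Reagents that add atoms: 3,4,5-trimethoxyphenylboronic acid, COc1cc(B(O)O)cc(OC)c1OC
Why: Boronic ester condensation; only the C3–OH/C19–OH pair is a 1,3-diol that can close a six-membered cyclic boronate (the same pair that forms the known 3,19-acetonide), so one equivalent of 2 caps it selectively, makes the substrate soluble in non-polar solvents and leaves C14–OH free, with no stereocentre touched.

Step 2
Reactants: 3 andrographolide 3,19-O-(3,4,5-trimethoxyphenyl)boronate; 2 3,4,5-trimethoxyphenylboronic acid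
Product: 5 3,19:12,14-bis-O-(3,4,5-trimethoxyphenyl)boronate of the target, via 14-O-boronic hemiester 4 (not isolated)
Conditions: 2 (1.2 equiv), N-[3,5-bis(trifluoromethyl)phenyl]-N′-(6′-methoxycinchonan-9-yl)thiourea (20 mol %, 9-epi-quinidine or 9-epi-quinine series, whichever is matched to the substrate), 4 Å molecular sieves, PhMe–CH2Cl2 (4:1), 45 °C, 36 h
Reagents that add atoms: 3,4,5-trimethoxyphenylboronic acid, COc1cc(B(O)O)cc(OC)c1OC
Why: Proposed new method: the free C14–OH condenses with 2 to the hemiester 4; the quinuclidine nitrogen of the catalyst binds boron and raises the nucleophilicity of the B–OH oxygen while the thiourea hydrogen-bonds the lactone carbonyl, so that oxygen adds 6-endo to C12 on the face that carries O14 (the only face the short tether can reach, which on the E-alkylidene is the 12R face), and the enol(ate) is then protonated at C13 on the open face opposite the boron bridge, the only face that gives the cis-fused dioxaborinane–lactone (13R), before O14 can be expelled; the closest known reaction type is the amine–thiourea-catalysed oxa-Michael addition of boronic acid hemiesters of γ- and δ-hydroxy enones (exo closure onto ketones), here extended to an endo closure onto an α-alkylidene-γ-butyrolactone whose anchoring hydroxyl sits on the α-branch and which creates a second stereocentre by protonation.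

Step 3
Reactants: 5 3,19:12,14-bis-O-(3,4,5-trimethoxyphenyl)boronate of the target
Product: 6 target
Conditions: 30% aq. H2O2 (6 equiv), KH2PO4/Na2HPO4 buffer (pH 7), THF, 0 °C to rt, 1 h
Reagents that add atoms: none
Why: Oxidative deboronation; hydroperoxide adds to each boron, the aryl group migrates to oxygen and the borate esters hydrolyse at pH 7, so all four C–O bonds keep their configuration, the neutral medium avoids C13 epimerisation, retro-aldol cleavage and dehydration of the β-hydroxy lactone, and the unactivated 1,1-disubstituted alkene does not react with H2O2 alone.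

**Compound list**

1 | andrographolide, (3E,4S)-3-{2-[(1R,4aS,5R,6R,8aS)-6-hydroxy-5-(hydroxymethyl)-5,8a-dimethyl-2-methylidenedecahydronaphthalen-1-yl]ethylidene}-4-hydroxyoxolan-2-one | C=C1CC[C@@H]2[C@](C)(CO)[C@H](O)CC[C@@]2(C)[C@@H]1C/C=C1/C(=O)OC[C@H]1O | starting material

2 | 3,4,5-trimethoxyphenylboronic acid | COc1cc(B(O)O)cc(OC)c1OC | starting material

3 | andrographolide 3,19-O-(3,4,5-trimethoxyphenyl)boronate (O3 and O19 bridged by B–Ar in a six-membered 1,3,2-dioxaborinane; C14–OH free; E-alkene and all stereocentres as in 1) | C=C1CC[C@@H]2[C@]3(C)COB(c4cc(OC)c(OC)c(OC)c4)O[C@@H]3CC[C@@]2(C)[C@@H]1C/C=C1/C(=O)OC[C@H]1O | intermediate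

4 | 14-O-[hydroxy(3,4,5-trimethoxyphenyl)boryl] hemiester of 3 (C14–O–B(Ar)–OH; not isolated) | C=C1CC[C@@H]2[C@]3(C)COB(c4cc(OC)c(OC)c(OC)c4)O[C@@H]3CC[C@@]2(C)[C@@H]1C/C=C1/C(=O)OC[C@H]1OB(O)c1cc(OC)c(OC)c(OC)c1 | intermediate

5 | 3,19:12,14-bis-O-(3,4,5-trimethoxyphenyl)boronate of the target (O3/O19 and O12/O14 each bridged by B–Ar; the O12/O14 dioxaborinane is cis-fused to the lactone at C13–C14, H13 and H14 cis, H12 trans to H13) | C=C1CC[C@@H]2[C@]3(C)COB(c4cc(OC)c(OC)c(OC)c4)O[C@@H]3CC[C@@]2(C)[C@@H]1C[C@@H](OB(c3cc(OC)c(OC)c(OC)c3)O4)[C@H]1C(=O)OC[C@H]14 | intermediate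

6 | (3R,4S)-3-{(1R)-1-hydroxy-2-[(1R,4aS,5R,6R,8aS)-6-hydroxy-5-(hydroxymethyl)-5,8a-dimethyl-2-methylidenedecahydronaphthalen-1-yl]ethyl}-4-hydroxyoxolan-2-one | C=C1CC[C@@H]2[C@](C)(CO)[C@H](O)CC[C@@]2(C)[C@@H]1C[C@@H](O)[C@H]1C(=O)OC[C@H]1O | target

**Totals**
Total step count: 3. Longest linear sequence: 3 steps (1 → 3 → 5 → 6).

**Steps most likely to fail, with fallbacks**

Step 2 (the proposed new oxa-Michael addition) is the most likely to fail. The lactone is a weaker acceptor than the enones for which hemiester additions are known. The enolate may also expel the C14 oxygen (E1cB) to give the 14-deoxy-12-hydroxy butenolide, and C13 may be protonated unselectively. Because the tether, not the catalyst, selects the C12 face, a mismatched catalyst should cost rate only. The fallback uses known chemistry and sets out from 3. Copper-catalysed conjugate borylation (B2pin2, 5 mol % CuCl, NaOtBu, 2,2′-bis(di-p-tolylphosphino)-1,1′-binaphthyl, MeOH, THF, rt) gives (12R,13R)-12-(pinacolboryl)-12,13-dihydroandrographolide 3,19-O-arylboronate F1. The ligand enantiomer that delivers boron to the 12R face cannot be predicted here and is fixed by a two-run screen; both are commercial. H2O2 in pH 7 buffer then converts C12–B into C12–OH with retention and removes the 3,19-arylboronate in the same operation. The sequence comes back to the route at 6, bypassing 5. Any C13 epimer from the protonation is removed by chromatography at the stage of 6.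

Step 3 is the second risk. Oxidation of the hindered cyclic boronates may be slow at pH 7, and raising the pH would cost 6 through dehydration or retro-aldol cleavage. The fallback sets out from 5 and comes back at 6. It is a non-oxidative boron transfer: transesterification with pinacol (10 equiv, MeOH–CH2Cl2, rt) moves both arylboron units onto pinacol and frees 6. It makes no new compound on the way (F0).

Step 1 is the third risk. The isolated boronate 3 may hydrolyse on handling, which would free the 3,19-diol to consume 2 in step 2 and blur the stoichiometry. The fallback sets out from 1 and comes back at 6, with a different protecting group. The known acetonide protection (2,2-dimethoxypropane, pyridinium p-toluenesulfonate, CH2Cl2, 40 °C) gives 3,19-O-isopropylideneandrographolide F2. The conditions of step 2 then give the target's 3,19-O-isopropylidene 12,14-O-arylboronate F3. H2O2 at pH 7 gives the target's 3,19-O-isopropylidene derivative F4. AcOH–H2O (7:3) at rt removes the acetonide to give 6.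

**Further compounds**

F1 | step 2 | (12R,13R)-12-(4,4,5,5-tetramethyl-1,3,2-dioxaborolan-2-yl)-12,13-dihydroandrographolide 3,19-O-(3,4,5-trimethoxyphenyl)boronate | C=C1CC[C@@H]2[C@]3(C)COB(c4cc(OC)c(OC)c(OC)c4)O[C@@H]3CC[C@@]2(C)[C@@H]1C[C@@H](B3OC(C)(C)C(C)(C)O3)[C@H]1C(=O)OC[C@H]1O
F0 | step 3 | none | none
F2 | step 1 | 3,19-O-isopropylideneandrographolide | C=C1CC[C@@H]2[C@]3(C)COC(C)(C)O[C@@H]3CC[C@@]2(C)[C@@H]1C/C=C1/C(=O)OC[C@H]1O
F3 | step 1 | 3,19-O-isopropylidene 12,14-O-(3,4,5-trimethoxyphenyl)boronate of the target | C=C1CC[C@@H]2[C@]3(C)COC(C)(C)O[C@@H]3CC[C@@]2(C)[C@@H]1C[C@@H](OB(c3cc(OC)c(OC)c(OC)c3)O4)[C@H]1C(=O)OC[C@H]14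
F4 | step 1 | 3,19-O-isopropylidene derivative of the target | C=C1CC[C@@H]2[C@]3(C)COC(C)(C)O[C@@H]3CC[C@@]2(C)[C@@H]1C[C@@H](O)[C@H]1C(=O)OC[C@H]1O
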